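**Retrosynthetic overview**
1. The nitrogen ring is closed last. The C1–C8a bond comes from a Bischler–Napieralski closure of an (S)-N-acetyl-1-arylpropan-2-amine.
2. Key move: two finished arenes are never coupled. The C1'–C4' ring of the naphthalene is grown on the arene. The 4'-naphthol comes from acid opening of a 1,4-epoxide, which comes from a Diels–Alder reaction of 3-methoxybenzyne with a 2-aryl-3-methylfuran (bonds C1'–C8a' and C4'–C4a'). The hindered axis appears only on aromatisation.
3. The aryl–furan bond is made by Suzuki coupling of a 2-bromo-3,5-dimethoxyphenyl unit with a small 3-methylfur-2-ylboronate.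
4. C-3 comes from the chiral pool. (S)-N-Boc-2-methylaziridine is opened at its CH2 by a 3,5-dimethoxyphenyl Grignard reagent under copper catalysis.
5. Ring order: the dimethoxybenzene and furan rings are bought, then the oxa-bridged ring is formed and becomes the naphthalene, then the dihydropyridine ring is closed.

Assumption: the SMILES fixes only C-3 (S) and cannot encode the hindered C-5/C-1' axis. C-3 is therefore set absolutely, and the two axial isomers (diastereomers with the same SMILES) are separated after the last step.

**Step 1**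
Reactants: 1 1-bromo-3,5-dimethoxybenzene; 2 tert-butyl (2S)-2-methylaziridine-1-carboxylate
Product: 4 tert-butyl N-[(2S)-1-(3,5-dimethoxyphenyl)propan-2-yl]carbamate, via 3,5-dimethoxyphenylmagnesium bromide 3 (not isolated)
Conditions: 1 (1.5 equiv), Mg, THF, reflux; then CuBr·SMe2 (10 mol %), 2, THF, −30 °C to 0 °C; H2O quench
Reagents that add atoms: none
Why: Copper-catalysed SN2 ring opening of an activated aziridine by an aryl Grignard reagent occurs at the unsubstituted CH2, so the C–N stereocentre bought with 2 is untouched and becomes C-3 with (S) configuration (the priority order N > CH2 > CH3 > H does not change).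

**Step 2**
Reactants: 4 tert-butyl N-[(2S)-1-(3,5-dimethoxyphenyl)propan-2-yl]carbamate
Product: 5 tert-butyl N-[(2S)-1-(2-bromo-3,5-dimethoxyphenyl)propan-2-yl]carbamate
Conditions: NBS (1.0 equiv), MeCN, 0 °C, dark
Reagents that add atoms: N-bromosuccinimide, O=C1CCC(=O)N1Br
Why: Electrophilic aromatic bromination of a 5-alkylresorcinol dimethyl ether goes ortho to one methoxy group and para to the other, the two such positions are equivalent and the site between both methoxy groups reacts more slowly, so one equivalent of NBS gives the 2-bromide without touching the carbamate or C-3.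

**Step 3**
Reactants: 5 tert-butyl N-[(2S)-1-(2-bromo-3,5-dimethoxyphenyl)propan-2-yl]carbamate; 6 4,4,5,5-tetramethyl-2-(3-methylfuran-2-yl)-1,3,2-dioxaborolane
Product: 7 tert-butyl N-[(2S)-1-[3,5-dimethoxy-2-(3-methylfuran-2-yl)phenyl]propan-2-yl]carbamate
Conditions: 6 (1.6 equiv), Pd(OAc)2 (5 mol %), SPhos (10 mol %), K3PO4, toluene/H2O 10:1, 90 °C
Reagents that add atoms: none
Why: In this Suzuki–Miyaura coupling the bulky electron-rich biarylphosphine lets zerovalent palladium insert into the di-ortho-substituted electron-rich bromide and couple before the fur-2-ylboronate protodeboronates, and the five-membered partner is far less demanding than a finished 2-methylnaphthalene.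

**Step 4**
Reactants: 7 tert-butyl N-[(2S)-1-[3,5-dimethoxy-2-(3-methylfuran-2-yl)phenyl]propan-2-yl]carbamate
Product: 9 tert-butyl N-acetyl-N-[(2S)-1-[3,5-dimethoxy-2-(3-methylfuran-2-yl)phenyl]propan-2-yl]carbamate, via lithium carbamate salt 8 (not isolated)
Conditions: LiHMDS (1.1 equiv), THF, −78 °C; AcCl (1.3 equiv), −78 °C to 0 °C
Reagents that add atoms: acetyl chloride, CC(=O)Cl
Why: N-acylation of a metalated carbamate gives the N-acetyl-N-Boc imide, which removes the only N–H before the aryne step and already installs the two carbons that become C-1 and its methyl group, while the amide base is too weak to lithiate the furan or to touch C-3.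

**Step 5**
Reactants: 9 tert-butyl N-acetyl-N-[(2S)-1-[3,5-dimethoxy-2-(3-methylfuran-2-yl)phenyl]propan-2-yl]carbamate; 10 3-methoxy-2-(trimethylsilyl)phenyl trifluoromethanesulfonate
Product: 12 tert-butyl N-acetyl-N-[(2S)-1-[3,5-dimethoxy-2-(5-methoxy-2-methyl-1,4-dihydro-1,4-epoxynaphthalen-1-yl)phenyl]propan-2-yl]carbamate (bridgehead diastereomers carried on together), via 3-methoxybenzyne 11 (not isolated)
Conditions: 10 (1.5 equiv), dry CsF (3 equiv), MeCN, rt; chromatography removes the minor regioisomer
Reagents that add atoms: none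
Why: Fluoride-induced 1,2-elimination gives the aryne, whose strain makes the aryne–furan Diels–Alder reaction early and fast enough to tolerate the twisted di-ortho-substituted aryl group; the regiochemistry drawn (OMe next to the C–H bridgehead) is favoured because the 3-methyl group makes the aryl-bearing furan carbon the more nucleophilic diene terminus, which pairs with the more electrophilic aryne carbon remote from OMe, and because it keeps OMe away from the bulky aryl group, while the two new bridgehead stereocentres need no control since step 6 destroys them.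

**Step 6**
Reactants: 12 tert-butyl N-acetyl-N-[(2S)-1-[3,5-dimethoxy-2-(5-methoxy-2-methyl-1,4-dihydro-1,4-epoxynaphthalen-1-yl)phenyl]propan-2-yl]carbamate
Product: 14 N-[(2S)-1-[2-(4-hydroxy-5-methoxy-2-methylnaphthalen-1-yl)-3,5-dimethoxyphenyl]propan-2-yl]acetamide, via N-Boc naphthol imide 13 (not isolated)
Conditions: HCl (4 M in dioxane), CH2Cl2, 0 °C to rt
Reagents that add atoms: none
Why: In this acid-catalysed isomerisation of a 1,4-epoxy-1,4-dihydronaphthalene to a 1-naphthol the protonated bridge ionises at the aryl-bearing bridgehead (a tertiary, allylic, doubly benzylic position conjugated to a 2,4-dimethoxyaryl donor), loss of the proton at the other bridgehead aromatises the ring and leaves the oxygen at C-4', the same acid then cleaves the Boc group to the acetamide, C-3 is untouched, and the biaryl axis arises here without control as a pair of atropo-diastereomers.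

**Step 7**
Reactants: 14 N-[(2S)-1-[2-(4-hydroxy-5-methoxy-2-methylnaphthalen-1-yl)-3,5-dimethoxyphenyl]propan-2-yl]acetamide
Product: 15 N-[(2S)-1-[2-(4,5-dimethoxy-2-methylnaphthalen-1-yl)-3,5-dimethoxyphenyl]propan-2-yl]acetamide
Conditions: MeI (1.5 equiv), K2CO3, DMF, rt
Reagents that add atoms: iodomethane, CI
Why: In this Williamson ether synthesis carbonate deprotonates only the naphthol (the acetamide N–H is far less acidic), and the naphtholate is methylated by SN2 on MeI despite its hydrogen bond to the peri methoxy group.

**Step 8**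
Reactants: 15 N-[(2S)-1-[2-(4,5-dimethoxy-2-methylnaphthalen-1-yl)-3,5-dimethoxyphenyl]propan-2-yl]acetamide
Product: 17 O-methylancistrocladinine, via N-alkylnitrilium triflate 16 (not isolated)
Conditions: Tf2O (1.1 equiv), 2-chloropyridine (1.2 equiv), CH2Cl2, −78 °C to rt; aq NaHCO3; preparative HPLC to part the two axial isomers
Reagents that add atoms: none
Why: In this Bischler–Napieralski cyclodehydration by electrophilic amide activation, triflation of the amide oxygen and loss of triflate give the nitrilium ion, which is attacked by the only free ortho position of the arene (ortho and para to the two methoxy groups) in a six-membered Friedel–Crafts closure, and C-3 stays (S) because no bond to it is broken and the weak base cannot epimerise it.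

**Compound list**
1 | 1-bromo-3,5-dimethoxybenzene | COc1cc(Br)cc(OC)c1 | starting material
2 | tert-butyl (2S)-2-methylaziridine-1-carboxylate | C[C@H]1CN1C(=O)OC(C)(C)C | starting material
3 | 3,5-dimethoxyphenylmagnesium bromide (not isolated) | COc1cc(OC)cc([Mg]Br)c1 | intermediate
4 | tert-butyl N-[(2S)-1-(3,5-dimethoxyphenyl)propan-2-yl]carbamate | COc1cc(OC)cc(C[C@H](C)NC(=O)OC(C)(C)C)c1 | intermediate
5 | tert-butyl N-[(2S)-1-(2-bromo-3,5-dimethoxyphenyl)propan-2-yl]carbamate | COc1cc(OC)c(Br)c(C[C@H](C)NC(=O)OC(C)(C)C)c1 | intermediate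
6 | 4,4,5,5-tetramethyl-2-(3-methylfuran-2-yl)-1,3,2-dioxaborolane | Cc1ccoc1B1OC(C)(C)C(C)(C)O1 | starting material
7 | tert-butyl N-[(2S)-1-[3,5-dimethoxy-2-(3-methylfuran-2-yl)phenyl]propan-2-yl]carbamate | COc1cc(OC)c(-c2occc2C)c(C[C@H](C)NC(=O)OC(C)(C)C)c1 | intermediate
8 | lithium salt of carbamate 7 (not isolated) | COc1cc(OC)c(-c2occc2C)c(C[C@H](C)[N-]C(=O)OC(C)(C)C)c1.[Li+] | intermediate
9 | tert-butyl N-acetyl-N-[(2S)-1-[3,5-dimethoxy-2-(3-methylfuran-2-yl)phenyl]propan-2-yl]carbamate | COc1cc(OC)c(-c2occc2C)c(C[C@H](C)N(C(C)=O)C(=O)OC(C)(C)C)c1 | intermediate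
10 | 3-methoxy-2-(trimethylsilyl)phenyl trifluoromethanesulfonate | COc1cccc(OS(=O)(=O)C(F)(F)F)c1[Si](C)(C)C | starting material
11 | 3-methoxybenzyne (not isolated) | COC1=CC=CC#C1 | intermediate
12 | tert-butyl N-acetyl-N-[(2S)-1-[3,5-dimethoxy-2-(5-methoxy-2-methyl-1,4-dihydro-1,4-epoxynaphthalen-1-yl)phenyl]propan-2-yl]carbamate, mixture at the two bridgeheads | COc1cccc2c1C1OC2(C(C)=C1)c1c(OC)cc(OC)cc1C[C@H](C)N(C(C)=O)C(=O)OC(C)(C)C | intermediate
13 | tert-butyl N-acetyl-N-[(2S)-1-[2-(4-hydroxy-5-methoxy-2-methylnaphthalen-1-yl)-3,5-dimethoxyphenyl]propan-2-yl]carbamate (not isolated) | COc1cc(OC)c(-c2c(C)cc(O)c3c(OC)cccc23)c(C[C@H](C)N(C(C)=O)C(=O)OC(C)(C)C)c1 | intermediate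
14 | N-[(2S)-1-[2-(4-hydroxy-5-methoxy-2-methylnaphthalen-1-yl)-3,5-dimethoxyphenyl]propan-2-yl]acetamide | COc1cc(OC)c(-c2c(C)cc(O)c3c(OC)cccc23)c(C[C@H](C)NC(C)=O)c1 | intermediate
15 | N-[(2S)-1-[2-(4,5-dimethoxy-2-methylnaphthalen-1-yl)-3,5-dimethoxyphenyl]propan-2-yl]acetamide | COc1cc(OC)c(-c2c(C)cc(OC)c3c(OC)cccc23)c(C[C@H](C)NC(C)=O)c1 | intermediate
16 | N-[(2S)-1-arylpropan-2-yl]acetonitrilium triflate derived from 15 (not isolated) | COc1cc(OC)c(-c2c(C)cc(OC)c3c(OC)cccc23)c(C[C@H](C)[N+]#CC)c1.[O-]S(=O)(=O)C(F)(F)F | intermediate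
17 | O-methylancistrocladinine, (3S)-5-(4,5-dimethoxy-2-methylnaphthalen-1-yl)-6,8-dimethoxy-1,3-dimethyl-3,4-dihydroisoquinoline | COc1cc(OC)c(-c2c(C)cc(OC)c3c(OC)cccc23)c2c1C(C)=N[C@@H](C)C2 | target

**Step count**
- Total step count: 8.
- Longest linear sequence: 8 steps (1 or 2 to 17). Compounds 6 and 10 are bought and enter directly.

**Three steps most likely to fail**

*Step 5 (aryne cycloaddition).*
- Risks: the di-ortho-substituted aryl group shields both faces of the furan, the methoxy group steers only moderately so a regioisomer can form, and fluoride may attack the imide.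
- The fallback sets out from 5 and comes back at 14. It replaces cycloaddition by carbonyl addition and reductive aromatisation.
- Bromide 5 is treated with MeLi (N–H) and then t-BuLi (Br/Li exchange) in THF at −78 °C to give the N,C-dilithio species F1.
- Commercial plumbagin (5-hydroxy-2-methyl-1,4-naphthoquinone) is O-methylated with MeI and Ag2O in CH2Cl2 to plumbagin methyl ether F2.
- The aryllithium adds 1,2 to the C-1 carbonyl of the quinone to give the para-quinol F3. The C-4 carbonyl is deactivated by the adjacent ring methoxy group and by the beta-methyl group.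
- Zn dust in AcOH removes the tertiary, vinylogously alpha-keto hydroxyl group and aromatises to the N-Boc naphthol F4.
- HCl in dioxane gives the amino naphthol F5. One equivalent of Ac2O in EtOAc/aqueous NaHCO3 then acetylates nitrogen only and delivers 14.

*Step 6 (bridge opening with Boc loss).*
- Risks: competing ionisation at the C-4' bridgehead (helped by the neighbouring methoxy group) followed by aryl migration, tert-butylation of the very electron-rich free naphthol, and air oxidation of that naphthol.
- The fallback sets out from 12 and comes back at 15. It alkylates the bridge oxygen instead of protonating it, so no free naphthol and no strong acid are present during aromatisation.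
- MeOTf with 2,6-di-tert-butyl-4-methylpyridine in CH2Cl2 methylates the bridging ether.
- The oxonium ion ionises at the aryl-bearing bridgehead and the hindered base removes the C-4' proton. This gives directly the N-acetyl-N-Boc dimethyl ether F6.
- TFA in CH2Cl2 then removes the Boc group to give 15, so steps 6 and 7 are both bypassed.

*Step 3 (Suzuki coupling).*
- Risks: slow oxidative addition into a hindered electron-rich bromide, against fast protodeboronation of the fur-2-ylboronate.
- The fallback sets out from 5 and comes back at 7. It builds the furan by carbonyl addition and dehydration instead of cross-coupling.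
- The N,C-dilithio species F1, made as above, is added at −78 °C to commercial 3-methylfuran-2(5H)-one to give the lactol F7.
- The lactol loses water on brief treatment with pyridinium p-toluenesulfonate in CH2Cl2. It aromatises to the 2-aryl-3-methylfuran 7, and the Boc group survives.

**Further compounds**
F1 | step 5 | tert-butyl N-lithio-N-[(2S)-1-(2-lithio-3,5-dimethoxyphenyl)propan-2-yl]carbamate | COc1cc(OC)c([Li])c(C[C@H](C)N([Li])C(=O)OC(C)(C)C)c1
F2 | step 5 | 5-methoxy-2-methylnaphthalene-1,4-dione | COc1cccc2c1C(=O)C=C(C)C2=O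
F3 | step 5 | tert-butyl N-[(2S)-1-[2-(1-hydroxy-5-methoxy-2-methyl-4-oxo-1,4-dihydronaphthalen-1-yl)-3,5-dimethoxyphenyl]propan-2-yl]carbamate, mixture at the carbinol carbon | COc1cccc2c1C(=O)C=C(C)C2(O)c1c(OC)cc(OC)cc1C[C@H](C)NC(=O)OC(C)(C)C
F4 | step 5 | tert-butyl N-[(2S)-1-[2-(4-hydroxy-5-methoxy-2-methylnaphthalen-1-yl)-3,5-dimethoxyphenyl]propan-2-yl]carbamate | COc1cc(OC)c(-c2c(C)cc(O)c3c(OC)cccc23)c(C[C@H](C)NC(=O)OC(C)(C)C)c1
F5 | step 5 | 4-[2-[(2S)-2-aminopropyl]-4,6-dimethoxyphenyl]-8-methoxy-3-methylnaphthalen-1-ol | COc1cc(OC)c(-c2c(C)cc(O)c3c(OC)cccc23)c(C[C@H](C)N)c1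
F6 | step 6 | tert-butyl N-acetyl-N-[(2S)-1-[2-(4,5-dimethoxy-2-methylnaphthalen-1-yl)-3,5-dimethoxyphenyl]propan-2-yl]carbamate | COc1cc(OC)c(-c2c(C)cc(OC)c3c(OC)cccc23)c(C[C@H](C)N(C(C)=O)C(=O)OC(C)(C)C)c1
F7 | step 3 | tert-butyl N-[(2S)-1-[2-(2-hydroxy-3-methyl-2,5-dihydrofuran-2-yl)-3,5-dimethoxyphenyl]propan-2-yl]carbamate, mixture at the lactol carbon | COc1cc(OC)c(C2(O)OCC=C2C)c(C[C@H](C)NC(=O)OC(C)(C)C)c1
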